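Readings and results were generated by integration with constants of no real substance; scatter was added.

In the smallest charge, the beta run, 0.80 M of starting material turned over at 0.0274 M min⁻¹ up to 8.00 min. Call this the draw, the average molar turnover from the start to a reading: in the epsilon run it is 0.0481 M min⁻¹, and in the alpha run 0.0434 M min⁻¹.

| setting | beta | epsilon | alpha | flask |
|---|---|---|---|---|
| starting material | 0.80 M | 1.2 M | 1.6 M | 1.6 M |
| gas | 130 mM (held) | 130 mM (held) | 130 mM (held) | 130 mM (held) |
| free catalyst | 3.9 mol% | 3.9 mol% | 1.9 mol% | 3.9 mol% |
| remark | run made earlier | run made earlier | run made earlier |  |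
| time |  |  |  | 8.0 min |

| run | time / min | target / % | starting material / % |
|---|---|---|---|
| beta | 0.667 | 0.9 | 98.7 |
| beta | 1.33 | 1.8 | 96.9 |
| beta | 2.50 | 6.1 | 93.5 |
| beta | 4.00 | 9.5 | 87.1 |
| beta | 8.00 | 16.3 | 72.6 |
| epsilon | 0.667 | 0.6 | 98.0 |
| epsilon | 1.33 | 2.9 | 96.9 |
| epsilon | 2.50 | 7.8 | 91.8 |
| epsilon | 4.00 | 11.4 | 83.9 |
| epsilon | 8.00 | 19.3 | 67.9 |
| alpha | 0.667 | 0.4 | 99.0 |
| alpha | 1.33 | 2.0 | 97.0 |
| alpha | 2.50 | 5.6 | 94.2 |
| alpha | 4.00 | 8.6 | 89.9 |
| alpha | 8.00 | 14.4 | 78.3 |

(readings scatter by 0.5 percentage points)

- what was read earlier has a scatter of 0.5 percentage points, one standard deviation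
- at the start none of the gas is in solution

- amount of target at 8.0 min, in percent of the starting material charged
- the change that raises the amount of target at 8.0 min, in percent of the starting material charged most ("none" if none brings more than 2 percentage points) (elm / oak / alder / none)
- amount of target at 8.0 min, in percent of the starting material charged, after oak

- elm: doubling the saturation concentration of gas, all else as stated
- oak: doubling the amount of free catalyst, all else as stated
- alder: doubling the transfer coefficient of the gas, all else as stated

Two extreme versions bracket the flask. If the passage of gas is already the rate-limiting step at the epsilon charge, the rate is zero-order in catalyst and starting material from that charge upward, and the flask draws what the epsilon run drew, 0.0481 M min⁻¹. If [gas] stays at 130 mM, the rate is first order in catalyst, and the flask draws the alpha value scaled by loading, 0.0891 M min⁻¹. From beta to epsilon, [starting material] and [free catalyst] each rose 1.50-fold and the draw 1.76-fold, more than flat and less than the 2.25-fold of first order in both. So I put the flask between the two versions and take the middle draw, 0.0686 M min⁻¹. Target was 60.1 % of the turnover in the epsilon run, so my estimate for the flask is 20.6 %. Elm raises the draw in both versions, oak in the second, alder in the first, so I choose elm.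

The forecast gives 18 %, 18.5 % after oak, and none as the best change, holding that “Target then depends only on conversion”. On the change, we differ.

The flask gives 19.8 %, and 24.9 % after oak. The best change is elm, worth 11 percentage points, against 5.1 points for oak and 5.9 points for alder.

    coupling partner + free catalyst ⇌ catalyst intermediate A (K = 5.80 M⁻¹, k = 1060 M⁻¹ min⁻¹)
    starting material + catalyst intermediate A ⇌ catalyst intermediate B (K = 5.84 M⁻¹, k = 4.72 M⁻¹ min⁻¹)
    catalyst intermediate B → free catalyst + target (k = 10.8 min⁻¹)
    gas ⇌ coupling partner, rate k4*(csat - [coupling partner]) (kL = 0.830 min⁻¹)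
    target ⇌ isomer of the product (K = 1.70, k = 0.176 min⁻¹)

With 68 % of starting material left, the flask's draw is 0.0638 M min⁻¹, more than 0.0481 M min⁻¹ and less than 0.0891 M min⁻¹, with coupling partner at 0.0525 M. Carried to the same flask left until 5.0 min, that draw leaves 80.1 % of the starting material, and that neighbouring flask holds 80 %.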